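## Structural features

Gnetofuran A is a 2,3-dihydrobenzofuran: the five-membered ring O1–C2–C3–C3a–C7a is fused to benzene ring B (C3a, C4–C7, C7a). C2 carries a 4-hydroxy-3-methoxyphenyl group (ring A), C3 a hydroxymethyl group, C7 a methoxy group, and C5 an (E)-ethenyl bridge to a 3,5-dihydroxyphenyl ring (ring C). C2 and C3 are the only stereocentres; they are adjacent, (2R,3S), with ring A and the hydroxymethyl group trans. The C2–O1 bond is fragile: it is a para-oxygenated benzylic aryl ether that ionises in acid and opens through a quinone methide once the ring A phenol is free and deprotonated. The resorcinol stilbene is also fragile, since it oxidises in base and can lose its E geometry. The connectivity is otherwise simple, so the real difficulty is the absolute configuration at C3 together with the trans relationship at the configurationally labile C2. The key step uses three facts: C2 and C3 are the two carbons of a stilbene-type alkene between ring A and ring B, the hydroxymethyl carbon on C3 is one formaldehyde, and O1 is a ring B phenol oxygen ortho to that alkene that can trap a cation at C2 stabilised by the para oxygen of ring A. The C5 carbon is para to O1 and meta to C3a, so as an ester it tempers the ring B phenol in the cationic step and later becomes the handle for ring C.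

## Logic of the disconnections

The last bonds cut are the three aryl O–Si bonds between 17 and 16. Free phenols on ring A and ring C cannot pass through base (the ring A phenoxide opens C2–O1, the resorcinol oxidises) or through the cationic step. The gain is that every earlier intermediate is a neutral silyl ether with one free hydroxyl group. The forward step must desilylate without touching the benzylic aryl ether, the stereocentres or the E-alkene.

The C=C bond between the C5 arm and ring C is cut next, giving 10 and 15. This removes ring C and the second styrenic alkene, which would compete for the electrophile and the acid in the key step. The gain is convergence and a dihydrobenzofuran with a single carbon at C5. The forward olefination must be E-selective and must tolerate the free C3 hydroxymethyl group, which is why all silyl ethers are bulky triisopropylsilyl groups that an alkoxide should not pick up.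

Between 10, 9 and 8 no skeletal bond is cut; only the oxidation level of the C5 carbon changes. The ester is kept for the key step because an aldehyde there would be the most basic site towards the chiral acid and a second carbonyl electrophile. The cost is two redox steps, and the oxidation must distinguish the benzylic C5 carbinol of 9 from the aliphatic C3 carbinol.

The central cut takes 8 back to 5 and 6 by breaking C3–CH2OH and O1–C2. Both stereocentres and the dihydrofuran ring disappear, leaving a flat E-stilbene and a one-carbon electrophile. The forward step has to deliver 6 to the alkene carbon next to ring B, on one face, and the ring B phenol has to close before a second molecule of 6 or a proton intervenes. Three features of 5 are chosen for this: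
- the ring A oxygen carries a triisopropylsilyl group, which should not be handed on from the oxocarbenium-like cation and survives later hydride and alkoxide;
- the C5 carbon is an ester, para to the phenol and meta to the alkene;
- the ring B phenol is the only free hydroxyl group, with both ortho positions and the para position substituted.

The aryl–vinyl bond between ring B and the alkene is cut in 5, giving 2 and 4. An aryl iodide ortho to a phenol and a terminal styrene are easy to make, and the coupling gives the E geometry directly. The forward coupling must tolerate a free ortho phenol and an aryl silyl ether.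

The C–I bond of 2 leads to 1, where the phenol directs the halogen to its only open ortho position. The O–Si bond of 4 leads to 3, which already holds the vinyl group.

For 15, the C–P bond is cut to 14, the C–Br bond to 13, the carbinol C–H to 12, and the two O–Si bonds to 11. Each forward step is a standard functional-group change on a robust silyl-protected arene.

## Other disconnections considered

Alternative 1: The cut runs through ring B at C3a–C4 and C7–C7a. C3a and C7a come from the α-carbon and the carbonyl carbon of the trans-disubstituted butyrolactone A2, and C4–C7 come from the bromopyrone ester A4. In the forward step the silyl ketene acetal A3 of A2 would add to A4 with its nucleophilic carbon at pyrone C6 and its acetal carbon at pyrone C3. Decarboxylative cycloreversion and elimination of the silyloxy group with the C3a hydrogen would then aromatise ring B onto the intact dihydrofuran, giving A1.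
- In its favour: both stereocentres would be set on a small lactone by established chemistry, the pyrone polarisation fixes the regiochemistry, and the C5 ester arrives in the same step.
- Against it: A1 carries bromine at C7, so a C–O coupling (for example CuI/NaOMe) is needed at a hindered position on a substrate with an ester and silyl ethers. The aromatisation must expel the silyloxy group and not the ring oxygen from the same ketal carbon, or the dihydrofuran opens. The lactone needs several steps of its own.
- Comparison: on stereochemical security and mechanistic precedent the alternative is the better plan, because its cascade belongs to a known reaction type and needs no new enantioselective step. On structure the chosen plan is better, since it delivers the C7 methoxy group directly. On step economy the chosen plan is better, because A1 still needs the same ester-to-aldehyde, olefination and deprotection end-game plus the bromine correction.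

Alternative 2: The cut is the C3–C3a bond, made by a 1,2-shift of ring B, so the dihydrofuran is traced to the six-membered ring of the chiral flavanone A6. In the forward step PhI(OAc)2 with H2SO4 in HC(OMe)3 would attack the enol ether of A6 at C3 with trivalent iodine. Ring B would migrate from the ketal carbon to C3 as iodobenzene leaves, and the old carbonyl carbon would become the methyl ester of A5.
- In its favour: this ring contraction is a known reaction class for flavanones and is expected to give the trans product. C2 can come from a known asymmetric conjugate arylation of a chromone. The C5 bromide of A5 would allow a direct Heck coupling to install ring C.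
- Against it: the competing 1,2-shift of the C2 aryl group to C3 (leading to an isoflavone) is favoured by electron-rich C2 aryl groups, which is why ring A must be worn as a pivalate. Strong acid can open the flavanone to the chalcone and erode C2. The oxidant is risky for the electron-rich arenes. The pivalate has to be exchanged before the C3 ester is reduced.
- Comparison: on mechanistic precedent the alternative is better. On step economy it is the equal of the chosen plan or slightly better, because the Heck end-game avoids the redox detour at C5. On stereocontrol the chosen plan sets both centres in one catalyst-controlled event, while the alternative must carry a labile benzylic centre through strong acid; neither is secure, so this point is even.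

Alternative 3: The cut removes C3a–C7a and C4–C5, so ring B is assembled from four pyrone carbons and a tethered terminal alkyne in the styrylpyrone ether A8. On heating, pyrone C3 and C6 would add across the alkyne and the bridged adduct would extrude its lactone bridge, forming ring B and the dihydrofuran together with the stilbene already present, to give A7.
- In its favour: it is the most convergent option, the tether dictates the regiochemistry, the stereocentres sit on an acyclic homopropargylic ether accessible by anti-selective allenylmetal addition, and only a global desilylation remains after the key step.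
- Against it: the ether bond between a hindered, easily ionised benzylic carbon and a 3-hydroxypyrone must be made without loss of configuration. A donor-substituted pyrone and an unactivated alkyne are electronically mismatched, so high temperature is expected, at which the styrylpyrone can isomerise or cyclise in other ways and the benzylic ether can ionise. The 3-oxy-4-methoxy-6-styrylpyrone is not a trivial building block.
- Comparison: on structure and on the sequence after the key step the alternative is better. On mechanism its reaction type is known but poorly matched electronically, whereas the chosen step is well matched but unprecedented, so this point is even. On total step count the two are about equal, with more of the alternative's effort and risk in making A8.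

Key step: step 4

Assumption: the antipode of the confined chiral acid that delivers the (3S) configuration is used; both antipodes are available from (R)- or (S)-BINOL.
Remark on the chemistry: 8 and 17 were checked atom by atom as (2R,3S)-trans and no correction to connectivity or configuration was needed; the only change to the key-step pair is that all phenol protecting groups are triisopropylsilyl ethers.

## Steps

Step 1
Reactants: 1 methyl vanillate
Product: 2 methyl 4-hydroxy-3-iodo-5-methoxybenzoate
Conditions: NIS (1.05 equiv), TsOH·H2O (10 mol%), MeCN, 0 °C → rt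
Reagents that add atoms: N-iodosuccinimide, O=C1CCC(=O)N1I
Why: Electrophilic aromatic iodination; the phenol directs to its only free ortho position (the para position holds the ester), so a single regioisomer is expected.

Step 2
Reactants: 3 2-methoxy-4-vinylphenol
Product: 4 triisopropyl(2-methoxy-4-vinylphenoxy)silane
Conditions: TIPSCl (1.2 equiv), imidazole (2.5 equiv), DMF, 0 °C → rt
Reagents that add atoms: chlorotriisopropylsilane, CC(C)[Si](Cl)(C(C)C)C(C)C
Why: Standard phenol silylation through the N-silylimidazolium species; the bulky silyl group is chosen to survive strong acid, hydride and alkoxide later and to resist migration.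

Step 3
Reactants: 2 methyl 4-hydroxy-3-iodo-5-methoxybenzoate; 4 triisopropyl(2-methoxy-4-vinylphenoxy)silane
Product: 5 methyl 4-hydroxy-3-methoxy-5-[(E)-2-[3-methoxy-4-(triisopropylsilyloxy)phenyl]ethenyl]benzoate
Conditions: Pd(OAc)2 (5 mol%), P(o-tol)3 (10 mol%), Et3N (3 equiv), DMF, 90 °C
Reagents that add atoms: none
Why: Heck reaction: zerovalent palladium formed from Pd(OAc)2 inserts into the C–I bond, syn carbopalladation at the terminal alkene carbon and syn β-hydride elimination should give the E-stilbene; free ortho-iodophenols are competent partners and Et3N is too weak a base to cleave the aryl silyl ether.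

Step 4
Reactants: 5 methyl 4-hydroxy-3-methoxy-5-[(E)-2-[3-methoxy-4-(triisopropylsilyloxy)phenyl]ethenyl]benzoate; 6 formaldehyde
Product: 8 methyl (2R,3S)-3-(hydroxymethyl)-7-methoxy-2-[3-methoxy-4-(triisopropylsilyloxy)phenyl]-2,3-dihydro-1-benzofuran-5-carboxylate, via ring A benzylic cation 7 (not isolated)
Conditions: confined chiral imidodiphosphorimidate acid (IDPi with 3,3′-diaryl-BINOL walls and N-triflyl groups, 5 mol%), 6 charged as paraformaldehyde (3 equiv), CHCl3/cyclohexane, −20 °C; then aq. NaHCO3/MeOH
Reagents that add atoms: none
Why: Proposed new method: the confined chiral acid activates formaldehyde (or a short oxymethylene oligomer) in its pocket, the alkene attacks through the carbon bonded to ring B so that the charge develops at C2 as the para-quinoid silyloxocarbenium ion 7, and the ortho-phenol of ring B then forms O1–C2. The closest known reaction type is the Brønsted-acid-catalysed asymmetric intermolecular Prins reaction of styrenes with paraformaldehyde, where a second formaldehyde traps the cation as a 1,3-dioxane; an internal phenol as the trap has not been shown. The dihydrofuran closes in a 5-exo-trig mode, the phenol oxygen adding to C2 of the exocyclic C2=C(ring A) bond of the quinoid cation. C3 is set in the C–C bond-forming event by the chiral counteranion, which exposes one enantiotopic face of the E-alkene to the bound electrophile. C2 is set by the substrate: closure occurs anti to the new hydroxymethyl group, and because C2–O1 can re-ionise under the acid the trans isomer is also the thermodynamic outcome. Regioselectivity (formaldehyde at C3, not C2) rests on ring A being the better cation-stabilising ring, since its para oxygen is conjugated with C2 while the ring B phenol is tied to the para ester, which sits meta to the alkene. Chemoselectivity over alkene protonation rests on low temperature and excess formaldehyde, which keep the acid hydrogen-bonded to oxygen bases; ring B cannot be hydroxymethylated because both ortho positions and the para position of its phenol are substituted, and hemiformals at the phenol or the product alcohol are reversible and cleaved in the basic work-up. If a 1,3-dioxane forms first, its benzylic C–O bond should ionise to the same cation 7 and funnel to 8.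

Step 5
Reactants: 8 methyl (2R,3S)-3-(hydroxymethyl)-7-methoxy-2-[3-methoxy-4-(triisopropylsilyloxy)phenyl]-2,3-dihydro-1-benzofuran-5-carboxylate
Product: 9 [(2R,3S)-7-methoxy-2-[3-methoxy-4-(triisopropylsilyloxy)phenyl]-2,3-dihydro-1-benzofuran-3,5-diyl]dimethanol
Conditions: i-Bu2AlH (4 equiv), CH2Cl2, −78 → 0 °C; aq. KNaC4H4O6 (potassium sodium tartrate)
Reagents that add atoms: none
Why: Hydride reduction of the aryl ester to the benzylic alcohol; the free alcohol only consumes one equivalent as its aluminium alkoxide, and the aryl silyl ether and the C2–O1 bond should not react at low temperature, so both stereocentres stay untouched.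

Step 6
Reactants: 9 [(2R,3S)-7-methoxy-2-[3-methoxy-4-(triisopropylsilyloxy)phenyl]-2,3-dihydro-1-benzofuran-3,5-diyl]dimethanol
Product: 10 (2R,3S)-3-(hydroxymethyl)-7-methoxy-2-[3-methoxy-4-(triisopropylsilyloxy)phenyl]-2,3-dihydro-1-benzofuran-5-carbaldehyde
Conditions: activated MnO2 (15 equiv), CH2Cl2, rt
Reagents that add atoms: none
Why: MnO2 oxidises benzylic alcohols on its surface through a pathway that needs the adjacent arene, so only the C5 carbinol should be oxidised and the aliphatic C3 hydroxymethyl group left; without water no over-oxidation to the acid is expected.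

Step 7
Reactants: 11 3,5-dihydroxybenzaldehyde
Product: 12 3,5-bis(triisopropylsilyloxy)benzaldehyde
Conditions: TIPSCl (2.3 equiv), imidazole (5 equiv), DMF, rt
Reagents that add atoms: chlorotriisopropylsilane, CC(C)[Si](Cl)(C(C)C)C(C)C
Why: Standard double silylation of a resorcinol; the bulky silyl ethers are needed to resist the alkoxide present in step 11.

Step 8
Reactants: 12 3,5-bis(triisopropylsilyloxy)benzaldehyde
Product: 13 [3,5-bis(triisopropylsilyloxy)phenyl]methanol
Conditions: NaBH4, EtOH/THF, 0 °C
Reagents that add atoms: none
Why: Borohydride reduction of an aryl aldehyde; the hindered aryl silyl ethers should tolerate the mildly basic medium at 0 °C.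

Step 9
Reactants: 13 [3,5-bis(triisopropylsilyloxy)phenyl]methanol
Product: 14 1-(bromomethyl)-3,5-bis(triisopropylsilyloxy)benzene
Conditions: CBr4, PPh3, CH2Cl2, 0 °C
Reagents that add atoms: carbon tetrabromide, BrC(Br)(Br)Br
Why: Appel reaction: the alkoxyphosphonium ion is displaced by bromide at the primary benzylic carbon under neutral conditions that leave the silyl ethers alone.

Step 10
Reactants: 14 1-(bromomethyl)-3,5-bis(triisopropylsilyloxy)benzene
Product: 15 diethyl [3,5-bis(triisopropylsilyloxy)benzyl]phosphonate
Conditions: P(OEt)3 (neat, 3 equiv), 130 °C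
Reagents that add atoms: triethyl phosphite, CCOP(OCC)OCC
Why: Michaelis–Arbuzov reaction: the phosphite displaces the benzylic bromide and the phosphonium intermediate is dealkylated by bromide; aryl silyl ethers are stable to neat phosphite at this temperature.

Step 11
Reactants: 10 (2R,3S)-3-(hydroxymethyl)-7-methoxy-2-[3-methoxy-4-(triisopropylsilyloxy)phenyl]-2,3-dihydro-1-benzofuran-5-carbaldehyde; 15 diethyl [3,5-bis(triisopropylsilyloxy)benzyl]phosphonate
Product: 16 [(2R,3S)-5-[(E)-2-[3,5-bis(triisopropylsilyloxy)phenyl]ethenyl]-7-methoxy-2-[3-methoxy-4-(triisopropylsilyloxy)phenyl]-2,3-dihydro-1-benzofuran-3-yl]methanol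
Conditions: 15 (2.2 equiv), NaH (2.2 equiv), THF, 0 °C; then 10, 0 °C → rt
Reagents that add atoms: none
Why: Horner–Wadsworth–Emmons olefination: the deprotonated benzylic phosphonate adds to the aldehyde and the oxaphosphetane collapses to the favoured E-stilbene; one equivalent of base is spent on the primary alcohol, whose alkoxide is a spectator, and the bulky silyl ethers should resist transfer to it.

Step 12
Reactants: 16 [(2R,3S)-5-[(E)-2-[3,5-bis(triisopropylsilyloxy)phenyl]ethenyl]-7-methoxy-2-[3-methoxy-4-(triisopropylsilyloxy)phenyl]-2,3-dihydro-1-benzofuran-3-yl]methanol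
Product: 17 gnetofuran A, 5-[(E)-2-[(2R,3S)-2-(4-hydroxy-3-methoxyphenyl)-3-(hydroxymethyl)-7-methoxy-2,3-dihydro-1-benzofuran-5-yl]ethenyl]benzene-1,3-diol
Conditions: Bu4NF (3.5 equiv), AcOH (3.5 equiv), THF, 0 °C
Reagents that add atoms: none
Why: Fluoride cleaves the three aryl Si–O bonds (strong Si–F bond, phenoxide leaving groups); the AcOH buffer keeps the medium from becoming basic enough to open the dihydrofuran through the ring A phenoxide or to oxidise the resorcinol, so C2, C3 and the E-alkene should be preserved.

## Compound list

1 | methyl vanillate (methyl 4-hydroxy-3-methoxybenzoate) | COc1cc(C(=O)OC)ccc1O | starting material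
2 | methyl 4-hydroxy-3-iodo-5-methoxybenzoate | COc1cc(C(=O)OC)cc(I)c1O | intermediate
3 | 2-methoxy-4-vinylphenol | COc1cc(C=C)ccc1O | starting material
4 | triisopropyl(2-methoxy-4-vinylphenoxy)silane | COc1cc(C=C)ccc1O[Si](C(C)C)(C(C)C)C(C)C | intermediate
5 | methyl 4-hydroxy-3-methoxy-5-[(E)-2-[3-methoxy-4-(triisopropylsilyloxy)phenyl]ethenyl]benzoate | COc1cc(/C=C/c2cc(C(=O)OC)cc(OC)c2O)ccc1O[Si](C(C)C)(C(C)C)C(C)C | intermediate
6 | formaldehyde (charged as paraformaldehyde) | C=O | starting material
7 | ring A benzylic cation at C2 with C3 already (S)-configured, ion-paired with the catalyst anion, formed and consumed in step 4 | COc1cc([CH+][C@H](CO)c2cc(C(=O)OC)cc(OC)c2O)ccc1O[Si](C(C)C)(C(C)C)C(C)C | intermediate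
8 | methyl (2R,3S)-3-(hydroxymethyl)-7-methoxy-2-[3-methoxy-4-(triisopropylsilyloxy)phenyl]-2,3-dihydro-1-benzofuran-5-carboxylate | COc1cc([C@@H]2Oc3c(OC)cc(C(=O)OC)cc3[C@H]2CO)ccc1O[Si](C(C)C)(C(C)C)C(C)C | intermediate
9 | [(2R,3S)-7-methoxy-2-[3-methoxy-4-(triisopropylsilyloxy)phenyl]-2,3-dihydro-1-benzofuran-3,5-diyl]dimethanol | COc1cc([C@@H]2Oc3c(OC)cc(CO)cc3[C@H]2CO)ccc1O[Si](C(C)C)(C(C)C)C(C)C | intermediate
10 | (2R,3S)-3-(hydroxymethyl)-7-methoxy-2-[3-methoxy-4-(triisopropylsilyloxy)phenyl]-2,3-dihydro-1-benzofuran-5-carbaldehyde | COc1cc([C@@H]2Oc3c(OC)cc(C=O)cc3[C@H]2CO)ccc1O[Si](C(C)C)(C(C)C)C(C)C | intermediate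
11 | 3,5-dihydroxybenzaldehyde | O=Cc1cc(O)cc(O)c1 | starting material
12 | 3,5-bis(triisopropylsilyloxy)benzaldehyde | O=Cc1cc(O[Si](C(C)C)(C(C)C)C(C)C)cc(O[Si](C(C)C)(C(C)C)C(C)C)c1 | intermediate
13 | [3,5-bis(triisopropylsilyloxy)phenyl]methanol | OCc1cc(O[Si](C(C)C)(C(C)C)C(C)C)cc(O[Si](C(C)C)(C(C)C)C(C)C)c1 | intermediate
14 | 1-(bromomethyl)-3,5-bis(triisopropylsilyloxy)benzene | BrCc1cc(O[Si](C(C)C)(C(C)C)C(C)C)cc(O[Si](C(C)C)(C(C)C)C(C)C)c1 | intermediate
15 | diethyl [3,5-bis(triisopropylsilyloxy)benzyl]phosphonate | CCOP(=O)(OCC)Cc1cc(O[Si](C(C)C)(C(C)C)C(C)C)cc(O[Si](C(C)C)(C(C)C)C(C)C)c1 | intermediate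
16 | [(2R,3S)-5-[(E)-2-[3,5-bis(triisopropylsilyloxy)phenyl]ethenyl]-7-methoxy-2-[3-methoxy-4-(triisopropylsilyloxy)phenyl]-2,3-dihydro-1-benzofuran-3-yl]methanol | COc1cc([C@@H]2Oc3c(OC)cc(/C=C/c4cc(O[Si](C(C)C)(C(C)C)C(C)C)cc(O[Si](C(C)C)(C(C)C)C(C)C)c4)cc3[C@H]2CO)ccc1O[Si](C(C)C)(C(C)C)C(C)C | intermediate
17 | gnetofuran A, 5-[(E)-2-[(2R,3S)-2-(4-hydroxy-3-methoxyphenyl)-3-(hydroxymethyl)-7-methoxy-2,3-dihydro-1-benzofuran-5-yl]ethenyl]benzene-1,3-diol | COc1cc([C@@H]2Oc3c(OC)cc(/C=C/c4cc(O)cc(O)c4)cc3[C@H]2CO)ccc1O | target

## Step count and risks

Total step count: 12. Longest linear sequence: 7 steps (1, 3, 4, 5, 6, 11, 12, from 1 to 17).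

Step 4 (the step with the new method). The most likely failures are:
- protonation of the alkene followed by phenol closure without uptake of formaldehyde;
- bond formation at the alkene carbon next to ring A;
- poor facial selectivity, because the substrate is larger and more Lewis-basic than the simple styrenes for which confined acids of this kind are known to work.

The fallback uses known chemistry, sets out from 4 and 2 and returns at 9. Ozonolysis of 4 with NaBH4 work-up would give [3-methoxy-4-(triisopropylsilyloxy)phenyl]methanol F1. Mitsunobu etherification of 2 with F1 (PPh3, DIAD, THF) would give methyl 3-iodo-5-methoxy-4-{[3-methoxy-4-(triisopropylsilyloxy)phenyl]methoxy}benzoate F2. Coupling of F2 with ethyl diazoacetate (Pd(PPh3)4, Ag2CO3, Et3N, toluene) would give methyl 3-(1-diazo-2-ethoxy-2-oxoethyl)-5-methoxy-4-{[3-methoxy-4-(triisopropylsilyloxy)phenyl]methoxy}benzoate F3. A chiral dirhodium tetracarboxylate such as Rh2(S-PTTL)4, or its antipode, whichever gives 2R, would insert the carbene into the benzylic C–H bond of the ether and close the ring as the cis diester 3-ethyl 5-methyl (2R,3S)-7-methoxy-2-[3-methoxy-4-(triisopropylsilyloxy)phenyl]-2,3-dihydro-1-benzofuran-3,5-dicarboxylate F4. Epimerisation at C3 with DBU would give the trans diester 3-ethyl 5-methyl (2R,3R)-7-methoxy-2-[3-methoxy-4-(triisopropylsilyloxy)phenyl]-2,3-dihydro-1-benzofuran-3,5-dicarboxylate F5. Reduction of both esters with i-Bu2AlH would deliver 9.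

Step 3. The most likely failures are catalyst deactivation by the ortho phenoxide, reductive loss of iodine, and arylation at the internal alkene carbon, because the styrene is electron-rich. The fallback sets out from 4 and 2 and returns at 5. Cross-metathesis of 4 with vinylboronic acid pinacol ester (second-generation Grubbs catalyst, RuCl2(=CHPh)(H2IMes)(PCy3)) would give (E)-2-{2-[3-methoxy-4-(triisopropylsilyloxy)phenyl]ethenyl}-4,4,5,5-tetramethyl-1,3,2-dioxaborolane F6. Suzuki–Miyaura coupling of F6 with 2 (PdCl2(dppf), K3PO4, dioxane/water) would give 5 with the alkene geometry fixed in advance.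

Step 11. The most likely failures are silyl transfer from an aryl oxygen to the sodium alkoxide of the C3 hydroxymethyl group and stalling of the olefination on the electron-rich aldehyde, because a strong base is unavoidable with a benzylic phosphonate. The fallback sets out from 14 and 10 and returns at 16. Heating 14 with PPh3 in toluene would give [3,5-bis(triisopropylsilyloxy)benzyl]triphenylphosphonium bromide F7. Wittig reaction of F7 with 10 under weak-base conditions (K2CO3, 18-crown-6, CH2Cl2), which do not form the alkoxide, would give 16 together with its Z isomer [(2R,3S)-5-[(Z)-2-[3,5-bis(triisopropylsilyloxy)phenyl]ethenyl]-7-methoxy-2-[3-methoxy-4-(triisopropylsilyloxy)phenyl]-2,3-dihydro-1-benzofuran-3-yl]methanol F8. Catalytic I2 would then isomerise F8 to 16.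

Step 12. The most likely failure is base-promoted opening of the dihydrofuran through the ring A phenoxide or oxidative decay of the resorcinol stilbene during desilylation and isolation from ammonium salts, because the product is a polyphenol with a labile benzylic ether. The fallback sets out from 16 and returns at 17. After the fluoride treatment, Ac2O and pyridine would be added to the same flask so that the product is isolated and purified as the tetraacetate [(2R,3S)-2-(4-acetoxy-3-methoxyphenyl)-5-[(E)-2-(3,5-diacetoxyphenyl)ethenyl]-7-methoxy-2,3-dihydro-1-benzofuran-3-yl]methyl acetate F9. Methanolysis of F9 (catalytic K2CO3, degassed MeOH, 0 °C, quench with an acidic resin) would then release 17 free of ammonium salts.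

## Further compounds

F1 | step 4 | [3-methoxy-4-(triisopropylsilyloxy)phenyl]methanol | COc1cc(CO)ccc1O[Si](C(C)C)(C(C)C)C(C)C
F2 | step 4 | methyl 3-iodo-5-methoxy-4-{[3-methoxy-4-(triisopropylsilyloxy)phenyl]methoxy}benzoate | COC(=O)c1cc(I)c(OCc2ccc(O[Si](C(C)C)(C(C)C)C(C)C)c(OC)c2)c(OC)c1
F3 | step 4 | methyl 3-(1-diazo-2-ethoxy-2-oxoethyl)-5-methoxy-4-{[3-methoxy-4-(triisopropylsilyloxy)phenyl]methoxy}benzoate | CCOC(=O)C(=[N+]=[N-])c1cc(C(=O)OC)cc(OC)c1OCc1ccc(O[Si](C(C)C)(C(C)C)C(C)C)c(OC)c1
F4 | step 4 | 3-ethyl 5-methyl (2R,3S)-7-methoxy-2-[3-methoxy-4-(triisopropylsilyloxy)phenyl]-2,3-dihydro-1-benzofuran-3,5-dicarboxylate (cis) | COc1cc([C@@H]2Oc3c(OC)cc(C(=O)OC)cc3[C@@H]2C(=O)OCC)ccc1O[Si](C(C)C)(C(C)C)C(C)C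
F5 | step 4 | 3-ethyl 5-methyl (2R,3R)-7-methoxy-2-[3-methoxy-4-(triisopropylsilyloxy)phenyl]-2,3-dihydro-1-benzofuran-3,5-dicarboxylate (trans) | COc1cc([C@@H]2Oc3c(OC)cc(C(=O)OC)cc3[C@H]2C(=O)OCC)ccc1O[Si](C(C)C)(C(C)C)C(C)C
F6 | step 3 | (E)-2-{2-[3-methoxy-4-(triisopropylsilyloxy)phenyl]ethenyl}-4,4,5,5-tetramethyl-1,3,2-dioxaborolane | COc1cc(/C=C/B2OC(C)(C)C(C)(C)O2)ccc1O[Si](C(C)C)(C(C)C)C(C)C
F7 | step 11 | [3,5-bis(triisopropylsilyloxy)benzyl]triphenylphosphonium bromide | CC(C)[Si](Oc1cc(C[P+](c2ccccc2)(c2ccccc2)c2ccccc2)cc(O[Si](C(C)C)(C(C)C)C(C)C)c1)(C(C)C)C(C)C.[Br-]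
F8 | step 11 | [(2R,3S)-5-[(Z)-2-[3,5-bis(triisopropylsilyloxy)phenyl]ethenyl]-7-methoxy-2-[3-methoxy-4-(triisopropylsilyloxy)phenyl]-2,3-dihydro-1-benzofuran-3-yl]methanol | COc1cc([C@@H]2Oc3c(OC)cc(/C=C\c4cc(O[Si](C(C)C)(C(C)C)C(C)C)cc(O[Si](C(C)C)(C(C)C)C(C)C)c4)cc3[C@H]2CO)ccc1O[Si](C(C)C)(C(C)C)C(C)C
F9 | step 12 | [(2R,3S)-2-(4-acetoxy-3-methoxyphenyl)-5-[(E)-2-(3,5-diacetoxyphenyl)ethenyl]-7-methoxy-2,3-dihydro-1-benzofuran-3-yl]methyl acetate | COc1cc([C@@H]2Oc3c(OC)cc(/C=C/c4cc(OC(C)=O)cc(OC(C)=O)c4)cc3[C@H]2COC(C)=O)ccc1OC(C)=O
A1 | alternative 1 | methyl (2R,3S)-7-bromo-2-[4-(tert-butyldimethylsilyloxy)-3-methoxyphenyl]-3-[(tert-butyldimethylsilyloxy)methyl]-2,3-dihydro-1-benzofuran-5-carboxylate (trans) | COc1cc([C@@H]2Oc3c(Br)cc(C(=O)OC)cc3[C@H]2CO[Si](C)(C)C(C)(C)C)ccc1O[Si](C)(C)C(C)(C)C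
A2 | alternative 1 | (4S,5R)-5-[4-(tert-butyldimethylsilyloxy)-3-methoxyphenyl]-4-[(tert-butyldimethylsilyloxy)methyl]dihydrofuran-2(3H)-one | COc1cc([C@@H]2OC(=O)C[C@H]2CO[Si](C)(C)C(C)(C)C)ccc1O[Si](C)(C)C(C)(C)C
A3 | alternative 1 | trimethylsilyl ketene acetal of A2, {[(4S,5R)-5-[4-(tert-butyldimethylsilyloxy)-3-methoxyphenyl]-4-[(tert-butyldimethylsilyloxy)methyl]-4,5-dihydrofuran-2-yl]oxy}trimethylsilane | COc1cc([C@@H]2OC(O[Si](C)(C)C)=C[C@H]2CO[Si](C)(C)C(C)(C)C)ccc1O[Si](C)(C)C(C)(C)C
A4 | alternative 1 | methyl 3-bromo-2-oxo-2H-pyran-5-carboxylate | COC(=O)C1=COC(=O)C(Br)=C1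
A5 | alternative 2 | methyl (2R,3R)-5-bromo-7-methoxy-2-(3-methoxy-4-pivaloyloxyphenyl)-2,3-dihydro-1-benzofuran-3-carboxylate (trans) | COc1cc([C@@H]2Oc3c(OC)cc(Br)cc3[C@H]2C(=O)OC)ccc1OC(=O)C(C)(C)C
A6 | alternative 2 | (2R)-6-bromo-8-methoxy-2-(3-methoxy-4-pivaloyloxyphenyl)chroman-4-one | COc1cc([C@@H]2Oc3c(OC)cc(Br)cc3C(=O)C2)ccc1OC(=O)C(C)(C)C
A7 | alternative 3 | tetrakis(tert-butyldimethylsilyl) ether of gnetofuran A | COc1cc([C@@H]2Oc3c(OC)cc(/C=C/c4cc(O[Si](C)(C)C(C)(C)C)cc(O[Si](C)(C)C(C)(C)C)c4)cc3[C@H]2CO[Si](C)(C)C(C)(C)C)ccc1O[Si](C)(C)C(C)(C)C
A8 | alternative 3 | 3-{[(1R,2S)-1-[4-(tert-butyldimethylsilyloxy)-3-methoxyphenyl]-2-[(tert-butyldimethylsilyloxy)methyl]but-3-yn-1-yl]oxy}-6-[(E)-2-[3,5-bis(tert-butyldimethylsilyloxy)phenyl]ethenyl]-4-methoxy-2H-pyran-2-one | COc1cc([C@H](OC2=C(OC)C=C(/C=C/c3cc(O[Si](C)(C)C(C)(C)C)cc(O[Si](C)(C)C(C)(C)C)c3)OC2=O)[C@H](CO[Si](C)(C)C(C)(C)C)C#C)ccc1O[Si](C)(C)C(C)(C)C
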